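**Retrosynthetic overview**
1. The target is disconnected at its two C–Br bonds on the last free ring positions, giving 3-bromo-5-methylbenzene-1,2-diol (exhaustive electrophilic bromination, no regiochemical choice).
2. That catechol is disconnected at one phenolic C–O bond, giving the symmetric, commercially available 2,6-dibromo-4-methylphenol (borate-templated, copper-catalysed ipso-hydroxylation of one of two equivalent C–Br bonds; the key step, and new).
3. Ring order: the benzene ring is bought intact. The only ring formed is a transient five-membered dioxaborole in step 1, hydrolysed in the same flask.

Assumption: the target has no stereocentre (achiral, planar arene), so it is a single compound as drawn and no stereocontrol is needed.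

**Step 1**
Reactants: 1 2,6-dibromo-4-methylphenol
Product: 4 3-bromo-5-methylbenzene-1,2-diol, via aryl borate 2 (not isolated), via cyclic catechol borate 3 (not isolated)
Conditions: B(OH)3 (1.5 equiv), CuI (10 mol %), 3,4,7,8-tetramethyl-1,10-phenanthroline (20 mol %), K3PO4 (2.5 equiv), 4 Å MS, DMSO, 100 °C, Ar; acidic aqueous work-up (pH 3)
Reagents that add atoms: boric acid, OB(O)O
Why: Proposed new method: a borate-templated intramolecular Ullmann hydroxylation, in which the phenoxide of 1 condenses with B(OH)3 to aryl borate 2, whose anionic B–O oxygen binds the phenanthroline-ligated monovalent copper centre next to one ortho C–Br, so that oxidative addition gives a six-membered trivalent-copper metallacycle (Cu–C–C–O–B–O) and C–O reductive elimination closes the five-membered dioxaborole 3; the chelated boron cannot reach the second C–Br (three adjacent oxygens cannot bind one boron), which stops the reaction at mono-hydroxylation and masks the catechol from copper or air oxidation until acidic hydrolysis of the B–O bonds releases 4; the closest known reaction types are the copper-catalysed Ullmann-type hydroxylation of aryl bromides with hydroxide and the palladium-catalysed hydroxylation of aryl halides with boric acid as hydroxide surrogate, neither shown in a tethered, mono-selective form on a 2,6-dibromophenol; no stereocentre is formed.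

**Step 2**
Reactants: 4 3-bromo-5-methylbenzene-1,2-diol
Product: 5 3,4,6-tribromo-5-methylbenzene-1,2-diol
Conditions: Br2 (2.1 equiv), AcOH, 15 °C to rt, dark; pour into water, filter
Reagents that add atoms: bromine, BrBr
Why: Electrophilic aromatic bromination, in which the only two remaining ring C–H positions are ortho and para to the C1 hydroxyl and both ortho to the methyl group, so exactly two brominations occur with no regiochemical choice, the methyl group is untouched in the dark, and no stereocentre is formed.

**Compound list**
1 | 2,6-dibromo-4-methylphenol | Cc1cc(Br)c(O)c(Br)c1 | starting material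
2 | 2,6-dibromo-4-methylphenyl dihydrogen borate (aryl borate) | Cc1cc(Br)c(OB(O)O)c(Br)c1 | intermediate
3 | 4-bromo-6-methyl-1,3,2-benzodioxaborol-2-ol (cyclic catechol borate) | Cc1cc(Br)c2OB(O)Oc2c1 | intermediate
4 | 3-bromo-5-methylbenzene-1,2-diol | Cc1cc(O)c(O)c(Br)c1 | intermediate
5 | 3,4,6-tribromo-5-methylbenzene-1,2-diol | Cc1c(Br)c(O)c(O)c(Br)c1Br | target

**Totals**
Total step count: 2. Longest linear sequence: 2.

**Steps most likely to fail**
The route has only two steps, so both are ranked and there is no third.

Most likely to fail: step 1, the proposed new method. The aryl borate may form only in low concentration, the B–O oxygen may be too weak a nucleophile at copper, and protodebromination or Ullmann diaryl ether formation may compete. The fallback uses known chemistry, sets out from 1 and comes back to the route at 4. Treat 1 with n-BuLi (2.1 equiv) in THF at −78 °C; this deprotonates the phenol and then exchanges one bromine for lithium, giving lithium 2-bromo-6-lithio-4-methylphenolate F1. The second bromine is not exchanged on the doubly metalated ring, and it is meta to the lithiated carbon, so no aryne can form. Trap with B(OMe)3 and hydrolyse with dilute HCl to (3-bromo-2-hydroxy-5-methylphenyl)boronic acid F2. Oxidise the C–B bond with 30% H2O2 and aqueous NaHCO3 in THF at 0 °C (1,2-aryl shift from boron to oxygen) to give 4.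

Second: step 2. Bromine may oxidise part of the catechol to the ortho-quinone, or bromination at the position flanked by Br and CH3 may stall. The fallback sets out from 4 and comes back at 5. Methylate both hydroxyls (MeI, K2CO3, acetone, reflux) to 1-bromo-2,3-dimethoxy-5-methylbenzene F3, which cannot be oxidised to a quinone. Brominate (Br2 2.2 equiv, AcOH, 40 °C) to 1,2,4-tribromo-5,6-dimethoxy-3-methylbenzene F4. Cleave both methyl ethers with BBr3 (CH2Cl2, −78 °C to rt) to give 5.

**Further compounds**
F1 | step 1 | lithium 2-bromo-6-lithio-4-methylphenolate | [Li]Oc1c(Br)cc(C)cc1[Li]
F2 | step 1 | (3-bromo-2-hydroxy-5-methylphenyl)boronic acid | Cc1cc(Br)c(O)c(B(O)O)c1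
F3 | step 2 | 1-bromo-2,3-dimethoxy-5-methylbenzene | COc1cc(C)cc(Br)c1OC
F4 | step 2 | 1,2,4-tribromo-5,6-dimethoxy-3-methylbenzene | COc1c(OC)c(Br)c(Br)c(C)c1Br
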